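## Analysis of the target

Betaethrin A (19) is an achiral diaryl ether made of two highly substituted benzene rings. Ring A is a methyl salicylate: C1 carries the ester, C2 a hydroxyl, C4 a methyl and C6 the ether oxygen, while C3 and C5 are unsubstituted. Ring B is bound through C1' to the same oxygen and carries a hydroxyl at C2', a methoxy group at C4' and an acetoxymethyl group at C6'. There is no stereocentre, so the task is one of regiochemistry and chemoselectivity only. The sensitive groups are the benzylic acetate (solvolysis, ionisation by Lewis acids, acyl transfer or elimination next to a phenoxide), the two phenols (ring B is an easily oxidised 4-methoxycatechol derivative) and the methyl ester. The hard part is the ether: both rings are electron-rich and three of the four positions ortho to the oxygen are substituted, so substitution or copper coupling on preformed arenes is unattractive. In addition, two phenols must be told apart from two methyl ethers and a primary alcohol. The strategy rests on the pattern of ring A: C1 (ester) lies between the oxygenated carbons C2 and C6, with the methyl on C4. This maps onto C3 (ester), C4 (aryloxy), C5 and C6 (methyl) of a 3-carbomethoxy-2-pyrone, with a two-carbon ketene acetal supplying C2 and C3.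

## Retrosynthetic reasoning

**19 back to 18.** The last cut is at the two oxygen–carbon bonds that mask the phenols: the O–CH3 bond at C2 of ring A and the acetal O–CH2 bond on the C2' oxygen. Both phenols are kept masked until the end so that the primary alcohol can be acetylated without competition. The C2 methyl ether differs from the C4' methyl ether by its position next to the ester, so a chelating boron Lewis acid can remove it selectively. The forward step must do this without ionising the benzylic acetate.

**18 back to 16.** The acetate is disconnected at its acyl–oxygen bond to the alcohol 17, and 17 at its O–Si bond to 16. An acetate next to a phenoxide would migrate or eliminate during the basic ether-forming step, so the benzylic oxygen travels as a silyl ether and is exchanged for acetate only after ring A exists.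

**16 back to 12 and 13.** Ring A is cut at C1–C2 and C3–C4. This removes the arene and leaves the pyrone 12, which already carries the ester, the aryloxy group and the methyl in the right order, plus the ketene acetal 13. The gain is that the hindered ether no longer has to be made on an arene. The forward reaction must be a regioselective inverse-demand cycloaddition, followed by decarboxylative cycloreversion and loss of one ketal methoxy group.

**12 back to 5 and 11.** The bond between the ether oxygen and pyrone C4 is cut. C4 is β to both the lactone carbonyl and the ester, so the forward step is an addition–elimination of the phenoxide of 11 on the sulfonate 5. It is not a substitution on an electron-rich benzene.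

**5 back to 1 and 2.** The sulfonate comes from the hydroxypyrone 4, which is cut at the C3–C4 bond and at the lactone O1–C2 bond into 1 (the acetoacetyl unit) and 2 (C2, C3 and the ester). The forward step needs 2 as its enolate, because neutral 2 would not intercept the acylating species released from 1. Lactonisation of the transient triketo diester 3 must outrun carbocyclisation.

**11 back to 6.** Phenol 11 is simplified by removing the silyl group (10), returning the hydroxymethyl group to the aldehyde (9), removing the methoxymethyl group (8), exchanging the C3 hydroxyl for bromine (7) and removing bromine (6). The aldehyde of 6 serves twice: it directs bromination to the one free position ortho to the phenol, and it makes the neighbouring phenol the less nucleophilic oxygen of the catechol dianion of 8, so that the other oxygen is protected selectively.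

## Alternatives that were turned down

**Alternative 1:** Ring B is disconnected at C1'–C6' and C4'–C5'. The forward key step is a (4+2) cycloaddition of the aryloxy silyloxy ketene-acetal diene A2, which carries ring A on its C1' oxygen, with the nitroacrylate A3. Base-induced loss of the nitro group and of one methoxy group then aromatises ring B to the phenol A1. In its favour, the nitro group is a strong and predictable regiochemical director, and the C2' phenol emerges free and already distinguished from the C4' methyl ether. On that point it is stronger than the chosen route, which needs a late deprotection. Against it, A2 is a tetra-oxygenated, hydrolytically fragile diene that must be built on a ring A phenol and enol-silylated with control of position and geometry. Its bonding terminus C1' bears the bulky ortho-ester aryloxy group. A1 also holds C6' at the carboxylate oxidation level. The end game must therefore reduce one ester next to the ring A methyl ester and then acetylate a primary alcohol beside two free phenols, and the benzyl groups must go by hydrogenolysis close to a benzylic C–O bond. The step count is similar to the chosen route, but the selectivity problems are moved to the last steps. The chosen route offers shelf-stable partners (12 and 13) and an end game in which no two hydroxyl groups of similar reactivity are ever free together.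

**Alternative 2:** Ring B is disconnected into the unsaturated diazo ketone A5 (C5', C6', C1' and the carbonyl carbon that becomes C2') and the alkoxyalkyne A6 (C3', C4'). In the forward sense, irradiation triggers a Wolff rearrangement to a vinylketene. This adds A6 by (2+2) cycloaddition, and 4π ring opening followed by 6π closure forms C2'–C3', C4'–C5' and C1'–C2' and gives the phenol A4. In its favour, the regiochemistry is inherent in the cascade, the C2' phenol is free and the acetate is already in place. A4 is a single deprotection from the target, the shortest end game of the four, and here it is clearly stronger. Against it, A5 combines a diazo ketone, a β-aryloxy enone open to addition–elimination and an allylic acetate prone to elimination. Its assembly on a ring A phenol would take six or seven delicate steps, and the enol ether geometry has to be set. A6 is volatile and unstable and must be made fresh. The photochemical step runs in the presence of other chromophores and passes through two ketenes that any nucleophile can intercept. The chosen route keeps the sensitive acetate out until two steps from the end and places its risk in one thermal step between robust compounds.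

**Alternative 3:** Ring A is disconnected at C5–C6 and C1–C2. The forward step is a (4+2) cycloaddition of the silyl vinylketene acetal A8 (C2 to C5) with the aryloxypropiolate A9 (C1 and C6), and loss of a methoxy group gives the salicylate A7. This is the closest relative of the chosen plan, since ring A is again made with the ether already present. It is stronger in that the C2 phenol is delivered free, so no aryl methyl ether has to be cleaved and the end game avoids a Lewis acid. Against it, A9 is an ynol ether ester that must be made from a hindered phenol such as 11 through a haloalkenyl ether and strong base, and such compounds hydrate and polymerise easily. The aryloxy donor sits on the very alkyne carbon (C6) that must accept the nucleophilic diene terminus, so it both cancels the ester activation and shields the reacting centre. In 12 the aryloxy group sits on C4, which is not a bonding terminus. A8 can also react through its α-carbon in a conjugate addition and give open-chain products. The chosen route forms the C–O bond by a simple addition–elimination on a stable pyrone and accepts one extra deprotection in return.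

Key step: step 9

Remark on the chemistry: the target has no stereocentre. The bridged intermediate 14 of the key step forms as a racemate, and its two bridgehead centres disappear on aromatisation.

## Route

Step 1
Reactants: 1 2,2,6-trimethyl-4H-1,3-dioxin-4-one; 2 dimethyl malonate
Product: 4 methyl 4-hydroxy-6-methyl-2-oxo-2H-pyran-3-carboxylate, via dimethyl (3-oxobutanoyl)malonate 3 (not isolated)
Conditions: NaH (1.0 equiv), THF, 0 °C; then 1, PhMe, 110 °C; then aq HCl
Reagents that add atoms: none
Why: Retro-(4+2) cleavage of the dioxinone above about 100 °C releases acetylketene, which C-acylates the sodium enolate of 2 to give 3. The enol oxygen of the acetyl group of 3 then attacks one ester (lactonisation with loss of methanol) to close the 4-hydroxy-2-pyrone, as in the classical diketene–malonate pyrone synthesis.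

Step 2
Reactants: 4 methyl 4-hydroxy-6-methyl-2-oxo-2H-pyran-3-carboxylate
Product: 5 methyl 6-methyl-4-{[(4-methylphenyl)sulfonyl]oxy}-2-oxo-2H-pyran-3-carboxylate
Conditions: TsCl, Et3N, CH2Cl2, 0 °C
Reagents that add atoms: 4-methylbenzenesulfonyl chloride, Cc1ccc(cc1)S(=O)(=O)Cl
Why: O-Sulfonylation of a vinylogous acid; the C4 hydroxyl is strongly acidic and its enolate reacts at oxygen with the sulfonyl chloride.

Step 3
Reactants: 6 2-hydroxy-5-methoxybenzaldehyde
Product: 7 3-bromo-2-hydroxy-5-methoxybenzaldehyde
Conditions: Br2, NaOAc, AcOH, rt
Reagents that add atoms: bromine, BrBr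
Why: Electrophilic aromatic bromination; the phenol is the strongest director and its only free ortho or para position is C3, which is also meta to the deactivating aldehyde.

Step 4
Reactants: 7 3-bromo-2-hydroxy-5-methoxybenzaldehyde
Product: 8 2,3-dihydroxy-5-methoxybenzaldehyde
Conditions: NaOH (aq), copper powder (Cu, cat.), reflux, N2; then aq HCl
Reagents that add atoms: sodium hydroxide, [Na+].[OH-]
Why: Copper-mediated Ullmann-type hydroxylation of an ortho-bromophenol, the reaction that converts 5-bromovanillin into 5-hydroxyvanillin. The phenoxide protects the aldehyde from Cannizzaro reaction, and exclusion of air protects the catechol.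

Step 5
Reactants: 8 2,3-dihydroxy-5-methoxybenzaldehyde
Product: 9 2-hydroxy-5-methoxy-3-(methoxymethoxy)benzaldehyde
Conditions: NaH (2.1 equiv), DMSO, rt; MOMCl (1.0 equiv), 0 °C → rt; aq NH4Cl
Reagents that add atoms: chloromethyl methyl ether, COCCl
Why: Selective alkylation of a catechol dianion. The C2 phenoxide is conjugated with the aldehyde and is the weaker nucleophile, so one equivalent of the electrophile reacts at the C3 oxygen, as is established for 2,3-dihydroxybenzaldehyde.

Step 6
Reactants: 9 2-hydroxy-5-methoxy-3-(methoxymethoxy)benzaldehyde
Product: 10 2-(hydroxymethyl)-4-methoxy-6-(methoxymethoxy)phenol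
Conditions: NaBH4, MeOH, 0 °C
Reagents that add atoms: none
Why: Borohydride reduction of an aryl aldehyde; the MOM ether and the aryl methyl ether are inert.

Step 7
Reactants: 10 2-(hydroxymethyl)-4-methoxy-6-(methoxymethoxy)phenol
Product: 11 2-({[tert-butyl(dimethyl)silyl]oxy}methyl)-4-methoxy-6-(methoxymethoxy)phenol
Conditions: TBSCl (1.05 equiv), imidazole, CH2Cl2, 0 °C
Reagents that add atoms: tert-butyl(chloro)dimethylsilane, CC(C)(C)[Si](C)(C)Cl
Why: Chemoselective silylation; the unhindered primary benzylic alcohol reacts faster than the doubly ortho-substituted phenol, as is known for salicyl alcohols.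

Step 8
Reactants: 5 methyl 6-methyl-4-{[(4-methylphenyl)sulfonyl]oxy}-2-oxo-2H-pyran-3-carboxylate; 11 2-({[tert-butyl(dimethyl)silyl]oxy}methyl)-4-methoxy-6-(methoxymethoxy)phenol
Product: 12 methyl 4-[2-({[tert-butyl(dimethyl)silyl]oxy}methyl)-4-methoxy-6-(methoxymethoxy)phenoxy]-6-methyl-2-oxo-2H-pyran-3-carboxylate
Conditions: Cs2CO3, MeCN, 0 °C → rt
Reagents that add atoms: none
Why: Addition–elimination (vinylic substitution) at pyrone C4, which is β to both the lactone and the ester carbonyl. The phenoxide adds in conjugate fashion and the stabilised enolate expels the sulfonate.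

Step 9
Reactants: 12 methyl 4-[2-({[tert-butyl(dimethyl)silyl]oxy}methyl)-4-methoxy-6-(methoxymethoxy)phenoxy]-6-methyl-2-oxo-2H-pyran-3-carboxylate; 13 1,1-dimethoxyethene
Product: 16 methyl 2-[2-({[tert-butyl(dimethyl)silyl]oxy}methyl)-4-methoxy-6-(methoxymethoxy)phenoxy]-6-methoxy-4-methylbenzoate, via bicyclic lactone adduct 14 (not isolated), via cyclohexadiene dimethyl ketal 15 (not isolated)
Conditions: 13 (5–8 equiv), PhMe, sealed tube, 120–140 °C
Reagents that add atoms: none
Why: The pyrone 12 is an electron-poor diene whose LUMO is lowered by the lactone carbonyl and the C3 ester, and 13 is an electron-rich dienophile, so the pair should undergo the inverse-electron-demand Diels-Alder reaction established for 3-carbomethoxy-2-pyrones with 1,1-dimethoxyethene. The (4+2) cycloaddition is concerted but asynchronous: the nucleophilic CH2 of 13 bonds to pyrone C6 ahead of the union of the acetal carbon with C3, which closes the six-membered carbocycle by intermolecular cycloaddition across C3 and C6 and gives the bridged lactone 14. Retro-(4+2) extrusion of CO2 from 14 gives the cyclohexadiene ketal 15, and 1,2-elimination of methanol (a C6 methoxy group and a C5 hydrogen of 15) makes ring A aromatic, so the new ring A bonds are C1-C2 and C3-C4. The two bridgehead stereocentres of 14 are transient and vanish on aromatisation, so no stereocontrol is required. The step needs regiochemistry (acetal carbon to C3, CH2 to C6) and cycloaddition in preference to conjugate addition–elimination at C4. The first is secured by the polarisation of the diene by the C3 ester and the lactone carbonyl, which makes C6 the acceptor terminus for the only nucleophilic carbon of 13; the second by neutral, aprotic thermal conditions. The 4-aryloxy group is a donor that raises the LUMO compared with 4-unsubstituted pyrones, which is why a sealed tube, heat and excess 13 are specified; the excess also traps the methanol set free, and the TBS and MOM ethers are inert.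

Step 10
Reactants: 16 methyl 2-[2-({[tert-butyl(dimethyl)silyl]oxy}methyl)-4-methoxy-6-(methoxymethoxy)phenoxy]-6-methoxy-4-methylbenzoate
Product: 17 methyl 2-[2-(hydroxymethyl)-4-methoxy-6-(methoxymethoxy)phenoxy]-6-methoxy-4-methylbenzoate
Conditions: TBAF, AcOH, THF, 0 °C → rt
Reagents that add atoms: none
Why: Fluoride cleavage of the Si–O bond. The acetic acid buffer keeps the alkoxide from attacking the ring A ester, which would close an eight-membered lactone, and spares the methyl ester.

Step 11
Reactants: 17 methyl 2-[2-(hydroxymethyl)-4-methoxy-6-(methoxymethoxy)phenoxy]-6-methoxy-4-methylbenzoate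
Product: 18 methyl 2-[2-(acetoxymethyl)-4-methoxy-6-(methoxymethoxy)phenoxy]-6-methoxy-4-methylbenzoate
Conditions: Ac2O, pyridine, DMAP (cat.), CH2Cl2, 0 °C → rt
Reagents that add atoms: acetic anhydride, CC(=O)OC(C)=O
Why: DMAP-catalysed acylation of the only free hydroxyl group; both phenols are still masked, so no selectivity is needed.

Step 12
Reactants: 18 methyl 2-[2-(acetoxymethyl)-4-methoxy-6-(methoxymethoxy)phenoxy]-6-methoxy-4-methylbenzoate
Product: 19 betaethrin A (methyl 2-[2-(acetoxymethyl)-6-hydroxy-4-methoxyphenoxy]-6-hydroxy-4-methylbenzoate)
Conditions: BCl3 (3.5 equiv), CH2Cl2, −78 → 0 °C; then H2O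
Reagents that add atoms: none
Why: Chelation-controlled ether cleavage; BCl3 bridges the ester carbonyl and the adjacent C2 methoxy oxygen in a six-membered chelate and chloride removes that methyl group. The MOM acetal is cleaved through its oxocarbenium ion, and the non-chelated C4' methyl ether and the acetate should remain at or below 0 °C.

## Compound list

1 | 2,2,6-trimethyl-4H-1,3-dioxin-4-one | CC1=CC(=O)OC(C)(C)O1 | starting material
2 | dimethyl malonate | COC(=O)CC(=O)OC | starting material
3 | dimethyl (3-oxobutanoyl)malonate | CC(=O)CC(=O)C(C(=O)OC)C(=O)OC | intermediate (not isolated)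
4 | methyl 4-hydroxy-6-methyl-2-oxo-2H-pyran-3-carboxylate | COC(=O)C1=C(O)C=C(C)OC1=O | intermediate
5 | methyl 6-methyl-4-{[(4-methylphenyl)sulfonyl]oxy}-2-oxo-2H-pyran-3-carboxylate | COC(=O)C1=C(OS(=O)(=O)c2ccc(C)cc2)C=C(C)OC1=O | intermediate
6 | 2-hydroxy-5-methoxybenzaldehyde | COc1ccc(O)c(C=O)c1 | starting material
7 | 3-bromo-2-hydroxy-5-methoxybenzaldehyde | COc1cc(Br)c(O)c(C=O)c1 | intermediate
8 | 2,3-dihydroxy-5-methoxybenzaldehyde | COc1cc(O)c(O)c(C=O)c1 | intermediate
9 | 2-hydroxy-5-methoxy-3-(methoxymethoxy)benzaldehyde | COCOc1cc(OC)cc(C=O)c1O | intermediate
10 | 2-(hydroxymethyl)-4-methoxy-6-(methoxymethoxy)phenol | COCOc1cc(OC)cc(CO)c1O | intermediate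
11 | 2-({[tert-butyl(dimethyl)silyl]oxy}methyl)-4-methoxy-6-(methoxymethoxy)phenol | COCOc1cc(OC)cc(CO[Si](C)(C)C(C)(C)C)c1O | intermediate
12 | methyl 4-[2-({[tert-butyl(dimethyl)silyl]oxy}methyl)-4-methoxy-6-(methoxymethoxy)phenoxy]-6-methyl-2-oxo-2H-pyran-3-carboxylate | COC(=O)C1=C(Oc2c(OCOC)cc(OC)cc2CO[Si](C)(C)C(C)(C)C)C=C(C)OC1=O | intermediate
13 | 1,1-dimethoxyethene | C=C(OC)OC | starting material
14 | methyl 5-[2-({[tert-butyl(dimethyl)silyl]oxy}methyl)-4-methoxy-6-(methoxymethoxy)phenoxy]-8,8-dimethoxy-1-methyl-3-oxo-2-oxabicyclo[2.2.2]oct-5-ene-4-carboxylate (racemate; the two bridgehead centres are tied by the bicycle) | COC(=O)C12C(Oc3c(OCOC)cc(OC)cc3CO[Si](C)(C)C(C)(C)C)=CC(C)(CC1(OC)OC)OC2=O | intermediate (not isolated)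
15 | methyl 2-[2-({[tert-butyl(dimethyl)silyl]oxy}methyl)-4-methoxy-6-(methoxymethoxy)phenoxy]-6,6-dimethoxy-4-methylcyclohexa-1,3-diene-1-carboxylate | COC(=O)C1=C(Oc2c(OCOC)cc(OC)cc2CO[Si](C)(C)C(C)(C)C)C=C(C)CC1(OC)OC | intermediate (not isolated)
16 | methyl 2-[2-({[tert-butyl(dimethyl)silyl]oxy}methyl)-4-methoxy-6-(methoxymethoxy)phenoxy]-6-methoxy-4-methylbenzoate | COC(=O)c1c(OC)cc(C)cc1Oc1c(OCOC)cc(OC)cc1CO[Si](C)(C)C(C)(C)C | intermediate
17 | methyl 2-[2-(hydroxymethyl)-4-methoxy-6-(methoxymethoxy)phenoxy]-6-methoxy-4-methylbenzoate | COC(=O)c1c(OC)cc(C)cc1Oc1c(OCOC)cc(OC)cc1CO | intermediate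
18 | methyl 2-[2-(acetoxymethyl)-4-methoxy-6-(methoxymethoxy)phenoxy]-6-methoxy-4-methylbenzoate | COC(=O)c1c(OC)cc(C)cc1Oc1c(OCOC)cc(OC)cc1COC(C)=O | intermediate
19 | betaethrin A, methyl 2-[2-(acetoxymethyl)-6-hydroxy-4-methoxyphenoxy]-6-hydroxy-4-methylbenzoate | COC(=O)c1c(O)cc(C)cc1Oc1c(O)cc(OC)cc1COC(C)=O | target

## Step count and least certain steps

Total: 12 steps. Longest linear sequence: 10 steps (steps 3 to 12, from 6 to 19); the pyrone branch (steps 1 and 2) joins at step 8.

**Step 9 (key step).** The donor at C4 may slow the cycloaddition so much that thermal polymerisation of the ketene acetal wins. Conjugate attack of the acetal at C4 with expulsion of the aryloxide, or exchange of the aryloxy group by the liberated methanol, may also compete. Elimination of methanol from the ketal may be incomplete. The fallback makes the ether on a preformed ring A by aromatic substitution. Setting out from 11, its potassium phenoxide (K2CO3, DMF, 80 °C) should displace one fluoride of purchased 2,6-difluoro-4-methylbenzaldehyde F1 to give 2-[2-({[tert-butyl(dimethyl)silyl]oxy}methyl)-4-methoxy-6-(methoxymethoxy)phenoxy]-6-fluoro-4-methylbenzaldehyde F2. NaOMe in MeOH/THF at 60 °C would then replace the second fluoride and give 2-[2-({[tert-butyl(dimethyl)silyl]oxy}methyl)-4-methoxy-6-(methoxymethoxy)phenoxy]-6-methoxy-4-methylbenzaldehyde F3. Pinnick oxidation (NaClO2, NaH2PO4, 2-methylbut-2-ene, t-BuOH/H2O) would give 2-[2-({[tert-butyl(dimethyl)silyl]oxy}methyl)-4-methoxy-6-(methoxymethoxy)phenoxy]-6-methoxy-4-methylbenzoic acid F4, and O-methylation of the carboxylate (MeI, K2CO3, DMF) brings the route back at 16.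

**Step 12.** The Lewis acid may ionise the benzylic C–O bond of the acetate, exchanging acetate for chloride, and prolonged exposure may also remove the C4' methyl group. The fallback changes the order and the basis of selectivity. Setting out from 17, BCl3 would be applied before the acetate is present, giving methyl 2-hydroxy-6-[2-hydroxy-6-(hydroxymethyl)-4-methoxyphenoxy]-4-methylbenzoate F5. The primary alcohol of F5 would then be acetylated by immobilised Candida antarctica lipase B with vinyl acetate in MTBE at 35 °C, a method that leaves phenols untouched, and the route comes back at 19.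

**Step 8.** The phenoxide may attack sulfur instead of C4 (sulfonyl transfer). The silyl group may migrate to the phenoxide oxygen so that the benzylic oxygen is etherified. The pyrone may be opened by attack at C2 or C6. The fallback uses an electrophile with a single reactive site. Setting out from 4, oxalyl chloride with catalytic DMF in CH2Cl2 should give the vinylogous acid chloride methyl 4-chloro-6-methyl-2-oxo-2H-pyran-3-carboxylate F6. This would be substituted by 11 with Cs2CO3 in MeCN and comes back at 12.

**Step 1.** The free ketene may self-condense faster than it is trapped, acylation may occur on oxygen, or the triketo diester may close by Claisen carbocyclisation instead of lactonisation. The fallback avoids a free ketene. Setting out from 2, its magnesium enolate (MgCl2, Et3N, MeCN, 0 °C) would be acetoacetylated by 4-methylideneoxetan-2-one F7 (diketene, purchased) through direct opening of the β-lactone at its acyl carbon. This comes back at 3, which is closed to 4 with acid as in step 1.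

## Further compounds

F1 | step 9 | 2,6-difluoro-4-methylbenzaldehyde (purchased) | Cc1cc(F)c(C=O)c(F)c1
F2 | step 9 | 2-[2-({[tert-butyl(dimethyl)silyl]oxy}methyl)-4-methoxy-6-(methoxymethoxy)phenoxy]-6-fluoro-4-methylbenzaldehyde | O=Cc1c(F)cc(C)cc1Oc1c(OCOC)cc(OC)cc1CO[Si](C)(C)C(C)(C)C
F3 | step 9 | 2-[2-({[tert-butyl(dimethyl)silyl]oxy}methyl)-4-methoxy-6-(methoxymethoxy)phenoxy]-6-methoxy-4-methylbenzaldehyde | O=Cc1c(OC)cc(C)cc1Oc1c(OCOC)cc(OC)cc1CO[Si](C)(C)C(C)(C)C
F4 | step 9 | 2-[2-({[tert-butyl(dimethyl)silyl]oxy}methyl)-4-methoxy-6-(methoxymethoxy)phenoxy]-6-methoxy-4-methylbenzoic acid | OC(=O)c1c(OC)cc(C)cc1Oc1c(OCOC)cc(OC)cc1CO[Si](C)(C)C(C)(C)C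
F5 | step 12 | methyl 2-hydroxy-6-[2-hydroxy-6-(hydroxymethyl)-4-methoxyphenoxy]-4-methylbenzoate | COC(=O)c1c(O)cc(C)cc1Oc1c(O)cc(OC)cc1CO
F6 | step 8 | methyl 4-chloro-6-methyl-2-oxo-2H-pyran-3-carboxylate | COC(=O)C1=C(Cl)C=C(C)OC1=O
F7 | step 1 | 4-methylideneoxetan-2-one (diketene, purchased) | C=C1CC(=O)O1
A1 | alternative 1 | benzyl 2-[3-(benzyloxy)-2-(methoxycarbonyl)-5-methylphenoxy]-3-hydroxy-5-methoxybenzoate | COC(=O)c1c(OCc2ccccc2)cc(C)cc1Oc1c(O)cc(OC)cc1C(=O)OCc1ccccc1
A2 | alternative 1 | methyl 2-(benzyloxy)-6-({(1Z)-4,4-dimethoxy-2-[(trimethylsilyl)oxy]buta-1,3-dien-1-yl}oxy)-4-methylbenzoate | COC(=O)c1c(OCc2ccccc2)cc(C)cc1O/C=C(\O[Si](C)(C)C)C=C(OC)OC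
A3 | alternative 1 | benzyl (2E)-3-nitroprop-2-enoate | O=C(OCc1ccccc1)/C=C/[N+](=O)[O-]
A4 | alternative 2 | methyl 2-[2-(acetoxymethyl)-6-hydroxy-4-methoxyphenoxy]-6-(methoxymethoxy)-4-methylbenzoate | COC(=O)c1c(OCOC)cc(C)cc1Oc1c(O)cc(OC)cc1COC(C)=O
A5 | alternative 2 | methyl 2-{[(1E)-2-(acetoxymethyl)-4-diazo-3-oxobut-1-en-1-yl]oxy}-6-(methoxymethoxy)-4-methylbenzoate | COC(=O)c1c(OCOC)cc(C)cc1O/C=C(\COC(C)=O)C(=O)C=[N+]=[N-]
A6 | alternative 2 | methoxyethyne | COC#C
A7 | alternative 3 | methyl 2-[2-({[tert-butyl(dimethyl)silyl]oxy}methyl)-4-methoxy-6-(methoxymethoxy)phenoxy]-6-hydroxy-4-methylbenzoate | COC(=O)c1c(O)cc(C)cc1Oc1c(OCOC)cc(OC)cc1CO[Si](C)(C)C(C)(C)C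
A8 | alternative 3 | (1Z)-1-methoxy-3-methyl-1-[(trimethylsilyl)oxy]buta-1,3-diene | C=C(C)/C=C(\O[Si](C)(C)C)OC
A9 | alternative 3 | methyl 3-[2-({[tert-butyl(dimethyl)silyl]oxy}methyl)-4-methoxy-6-(methoxymethoxy)phenoxy]prop-2-ynoate | COC(=O)C#COc1c(OCOC)cc(OC)cc1CO[Si](C)(C)C(C)(C)C
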